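## Structural features

The target is built on a 5,5'-linked biphenyl (rings B and C, each a 4-hydroxy-3-methoxyphenyl unit). Ring B carries an oxolane and ring C a tetralin, each para to the phenolic oxygen. The oxolane (O1, C2–C5) has ring B on C2, CH2OH on C3 and, on C4, a tertiary hydroxyl together with a 3-hydroxy-4-methoxybenzyl group (ring A). Its three contiguous stereocentres are 2S,3R,4S, with the C2 aryl trans to the C3 arm and the C4 hydroxyl trans to that arm. The tetralin is fused to ring D (7-hydroxy-6-methoxy) and carries ring C on C1, CH2OH on C2 and OH plus CH2OH on C3 (1S,2S,3S, C1 aryl trans to the C2 arm); the biaryl insulates this triad from the oxolane triad, so neither can control the other. Fragile points are the four free phenols (oxidation), the p-hydroxybenzylic C2–O1 bond of the oxolane (acid ionization, hydrogenolysis), the doubly benzylic C1–H of the tetralin and the two tertiary carbinols. The real difficulty is the pair of fully substituted carbinol carbons, each next to a stereocentre, on a biaryl whose two halves are electronically almost identical yet must be elaborated differently. The key step exploits the oxolane: C3 with its CH2OH branch is the internal carbon of a terminal epoxide and becomes a radical, while C4, which must end up with oxygen and the ring A benzyl group, is the near carbon of an aryl alkyne; one C3–C4 bond closes the ring and leaves a benzylidene for later hydration.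

## Logic of the disconnections

35 ⇒ 34 ⇒ 33. Five O–benzyl bonds, the two C–O bonds of the isopropylidene acetal and the O–Si bond are cut last. The free phenols and the polyol are tolerable only at the end, so all earlier chemistry runs on a non-phenolic substrate. The forward steps must spare the benzylic C2–O1 bond of the oxolane, both in acid and under hydrogen.

33 ⇒ 32 ⇒ 31 ⇒ 30. The C4–OH bond and one benzylic C–H bond are cut, which traces the tertiary carbinol to a trisubstituted exocyclic alkene through its epoxide. This turns the quaternary centre into a facial-selectivity problem on a ring that already holds C2 and C3. Oxygen must enter anti to the C3 arm (hence the silyl ether in 31), and hydride must open 32 at the benzylic carbon.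

30 ⇒ 28. The C3–C4 bond is cut. Ring, C–C bond and the C3 stereocentre disappear together, leaving an acyclic ether with a single controlling stereocentre. The forward step must generate the radical at the internal epoxide carbon, close 5-exo-dig and place the C3 arm trans to the C2 aryl.

28 ⇒ 22 + 27. The propargylic O–CH2 bond is cut. The ring A alkyne is split off as a small electrophile, so the complex half enters as an alkoxide. The alkylation has to outrun epoxide migration in that alkoxide.

27 ⇒ 26 ⇒ 24 + 25, and 24 ⇒ 23. The C–Br bond and then the aryl–alkyne bond are cut. Ring A is reduced to a bromophenol and a three-carbon alkynol. The cross-coupling must work on an electron-rich aryl bromide.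

22 ⇒ 21 ⇒ 20. The oxirane C–O bonds and the bond between the carbinol carbon and the vinyl group are cut. The whole epoxy carbinol collapses to a formyl group. Because the remote tetralin cannot bias the addition, the forward epoxidation must select one carbinol epimer by reagent control.

20 ⇒ 17 + 19, and 19 ⇒ 18 ⇒ 1. The biaryl bond is cut. This avoids desymmetrizing a symmetrical dialdehyde and avoids carrying a masked formyl group through enolate, acid and hydride steps; both halves come from 1. The coupling must tolerate two ortho alkoxy groups and a free aldehyde.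

17 ⇒ 16 ⇒ 15 ⇒ 14. Two O–benzyl bonds are cut, then the C1–C8a bond of the tetralin. The carbocycle and the C1 stereocentre are traced to an open-chain phenol. The forward step needs exactly one free phenol (ring C) so that only its benzylic carbon is oxidized, and ring D must attack para to its methoxy group.

14 ⇒ 13 ⇒ 12 ⇒ 11. The allyl–O bond, the acetal C–O bonds and the C–H bonds of two CH2OH groups are cut. The triol is traced to a diacid derivative in which both stereocentres are α to carbonyl groups. The acetal must form on the 1,2-diol so that the tertiary hydroxyl and its CH2OH cannot trap the quinone methide.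

11 ⇒ 8 + 10, and 10 ⇒ 9. The bond between the quaternary carbinol carbon and the ring D benzylic carbon is cut. The quaternary centre becomes a tertiary one stored in an acetal. The alkylation must occur with retention.

8 ⇒ 7 ⇒ 6 ⇒ 5 + 4, and 4 ⇒ 3 ⇒ 2 ⇒ 1. The acetal C–O bonds, the ester C–O bonds and the bond between C3 of the succinate and the ring C benzylic carbon are cut. Everything is traced to 5, whose single stereocentre must direct the first benzylation anti.

## Other disconnections considered

Alternative 1: The cut is the C1–C8a bond of the tetralin, made last from the bis-oxolane A2, in which ring C carries a second oxolane bearing a free 4-hydroxy-3-methoxybenzyl group. Forward, acid would ionize the benzylic C–O bond of that oxolane and its pendant arene would close onto the cation para to OMe to give A1, the target as its ring A tosylate. In its favour, the tetralin ring and C1 appear in one late step, and the ring A arene is doubly mismatched as a nucleophile (no position para to OMe, sulfonate deactivation), so ionization of its oxolane should only reverse. The cationic closure is the same reaction type the chosen plan uses in step 12, so the two are equal on the mechanism of tetralin formation. Against it, both benzylic C–O bonds ionize equally, so C2 of the surviving oxolane can epimerize. A2 needs two oxolanes with different benzyl groups on a near-symmetrical biaryl, so a two-directional synthesis is not available. The tosylate must finally be removed from a polyphenol. Its step economy could be better than the chosen plan if A2 were easy to reach; structurally it moves the whole difficulty into A2.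

Alternative 2: The cut is C3–C4 of the tetralin. Forward, a chiral triazolylidene would convert the ring D aldehyde of keto aldehyde A4 into a Breslow intermediate that adds to the α-benzyloxy ketone, giving the α-hydroxy tetralone A3. In its favour, the quaternary carbinol is made catalytically under mild conditions with no cationic intermediate, so C1 is not exposed to ionization; here it is the better plan. The C4 carbonyl is benzylic and might be removed in the final hydrogenolysis. Against it, A4 has an epimerizable α-stereocentre with a β-benzyloxy group (risk of elimination under the basic carbene conditions), and catalyst control at C3 must override or match the existing C1/C2 centres. The diarylmethine stereocentre of A4 has to be built acyclically. The alternative addresses only the tetralin and would replace steps 4–13; the oxolane would still need the chosen key step. The stoichiometric chiral-pool alkylations of the chosen plan are longer but each has a predictable stereochemical course.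

Alternative 3: The cut is O1–C2 of the oxolane. Forward, Ag2O would oxidize the single free phenol (ring B) of triol A6 to a p-quinone methide, and the primary hydroxyl on the carbinol carbon would add to it to give A5; only that hydroxyl can form a five-membered ring. In its favour, C3 and C4 of the oxolane would come from the same malate sequence that gives 12, with no resolution and no epoxidation/hydride sequence. On stereochemical economy this alternative is better than the chosen plan, and on the ring-forming mechanism it matches step 12. Against it, it needs a second full malate sequence carrying a ring B coupling handle and a second orthogonally freed phenol. C2 would be set under kinetic control, with uncertainty comparable to the 2,3-selectivity of the radical closure. The tetralin acetonide would have to be introduced after the acidic dioxolanone chemistry of the second sequence. Overall length would be similar; the chosen plan forms a C–C bond and the ring at once and keeps all phenols protected to the end.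

Key step: step 23

Remarks on the chemistry (before the steps):
- **Malate configuration.** Anti-selective enolate benzylation followed by retentive dioxolanone benzylation maps an (S)-malate, not an (R)-malate, onto the (1S,2S,3S)-tetralin; an (R)-malate would end in the enantiomeric tetralin, so the route starts from diisopropyl (S)-malate.
- **Tartrate sense.** The carbinol epimer needed for oxolane C2 is the one consumed with D-(−)-tartrate. Its descriptor changes from S (allylic alcohol) to R (epoxy alcohol and ether) to S (oxolane) only through priority changes.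
- **Biaryl.** The biaryl is made by cross-coupling two halves derived from 5-bromovanillin instead of from the preformed symmetrical dialdehyde, whose second formyl group would have to be carried masked through enolate, acid and hydride steps.
- **Assumption.** The benzylidene of 30 is drawn E (aryl syn to C3). Either geometry would serve, because that carbon becomes CH2 in step 26.
- **Abbreviations in names.** Tet = (1S,2S,3S)-7-(benzyloxy)-2-[(benzyloxy)methyl]-6-methoxy-1,2,3,4-tetrahydronaphthalen-1-yl whose C3 is the spiro carbon of a 2,2-dimethyl-1,3-dioxolane (dioxolane O and dioxolane CH2 both on C3). ArBC = 4-(benzyloxy)-3-methoxy-5-[2-(benzyloxy)-3-methoxy-5-(Tet)phenyl]phenyl, bonded through C1. Oxolane numbering is O1, C2 (aryl), C3, C4, C5 throughout.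

## Steps

Step 1
Reactants: 1 5-bromovanillin (3-bromo-4-hydroxy-5-methoxybenzaldehyde)
Product: 2 3-bromo-5-methoxy-4-(prop-2-enyloxy)benzaldehyde
Conditions: allyl bromide, K2CO3, DMF, rt
Reagents that add atoms: allyl bromide, C=CCBr
Why: Williamson ether synthesis on the phenoxide; the allyl ether is chosen because zerovalent palladium can later remove it beside benzyl ethers.

Step 2
Reactants: 2 3-bromo-5-methoxy-4-(prop-2-enyloxy)benzaldehyde
Product: 3 [3-bromo-5-methoxy-4-(prop-2-enyloxy)phenyl]methanol
Conditions: NaBH4, MeOH, 0 °C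
Reagents that add atoms: none
Why: Borohydride reduction of an aromatic aldehyde; aryl bromide and allyl ether are inert.

Step 3
Reactants: 3 [3-bromo-5-methoxy-4-(prop-2-enyloxy)phenyl]methanol
Product: 4 1-bromo-5-(bromomethyl)-3-methoxy-2-(prop-2-enyloxy)benzene
Conditions: PBr3, CH2Cl2, 0 °C
Reagents that add atoms: phosphorus tribromide, BrP(Br)Br
Why: Alcohol-to-bromide conversion through the phosphite ester (SN2); the electron-rich benzylic alcohol reacts cleanly at 0 °C.

Step 4
Reactants: 5 diisopropyl (S)-malate; 4 1-bromo-5-(bromomethyl)-3-methoxy-2-(prop-2-enyloxy)benzene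
Product: 6 diisopropyl (2S,3R)-3-{[3-bromo-5-methoxy-4-(prop-2-enyloxy)phenyl]methyl}-2-hydroxybutanedioate
Conditions: LiN(SiMe3)2 (2.1 equiv), THF, −78 °C; then 4, −78 to −15 °C
Reagents that add atoms: none
Why: Fráter–Seebach alkylation: the chelated lithium alkoxide enolate is benzylated on the face anti to the alkoxide, so the 2S centre sets the new 3R centre (future tetralin C2).

Step 5
Reactants: 6 diisopropyl (2S,3R)-3-(arylmethyl)-2-hydroxybutanedioate
Product: 7 (2S,3R)-3-{[3-bromo-5-methoxy-4-(prop-2-enyloxy)phenyl]methyl}-2-hydroxybutanedioic acid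
Conditions: KOH, H2O/1,4-dioxane, rt; then cold dilute HCl to pH 2
Reagents that add atoms: potassium hydroxide, [K+].[OH-]
Why: Saponification; the carboxylate groups formed suppress enolization, so both α-centres should be kept.

Step 6
Reactants: 7 (2S,3R)-3-(arylmethyl)-2-hydroxybutanedioic acid
Product: 8 (2R)-3-[3-bromo-5-methoxy-4-(prop-2-enyloxy)phenyl]-2-[(2S,4S)-2-tert-butyl-5-oxo-1,3-dioxolan-4-yl]propanoic acid (cis-dioxolanone)
Conditions: tBuCHO, p-TsOH (cat.), H2SO4 (cat.), CH2Cl2/pentane, reflux, water separator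
Reagents that add atoms: pivalaldehyde, CC(C)(C)C=O
Why: Acetalization of the α-hydroxy acid gives the five-membered dioxolanone in preference to the six-membered dioxanone; under thermodynamic control tert-butyl sits cis to the side chain, so the acetal carbon stores the configuration of the carbinol carbon.

Step 7
Reactants: 9 [4-(benzyloxy)-3-methoxyphenyl]methanol
Product: 10 1-(benzyloxy)-4-(bromomethyl)-2-methoxybenzene
Conditions: PBr3, Et2O, 0 °C
Reagents that add atoms: phosphorus tribromide, BrP(Br)Br
Why: Standard bromination of an electron-rich benzylic alcohol; the product is used without storage.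

Step 8
Reactants: 8 cis-dioxolanone acid; 10 1-(benzyloxy)-4-(bromomethyl)-2-methoxybenzene
Product: 11 (2R)-2-[(2S,4S)-4-{[4-(benzyloxy)-3-methoxyphenyl]methyl}-2-tert-butyl-5-oxo-1,3-dioxolan-4-yl]-3-[3-bromo-5-methoxy-4-(prop-2-enyloxy)phenyl]propanoic acid
Conditions: LiN(SiMe3)2 (2.2 equiv), THF, −78 °C; then 10, −78 to −20 °C
Reagents that add atoms: none
Why: Dioxolanone enolate alkylation (self-regeneration of a stereocentre): the carboxylate enolate dianion is benzylated on the face opposite tert-butyl, so the benzyl group replaces H with retention and creates the quaternary carbinol carbon (future tetralin C3).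

Step 9
Reactants: 11 doubly benzylated dioxolanone acid
Product: 12 (2S,3S)-2-{[4-(benzyloxy)-3-methoxyphenyl]methyl}-3-{[3-bromo-5-methoxy-4-(prop-2-enyloxy)phenyl]methyl}butane-1,2,4-triol
Conditions: LiAlH4, THF, 0 °C to rt
Reagents that add atoms: none
Why: Hydride reduction of the carboxylic acid and of the acyl acetal; the dioxolanone collapses to the diol and pivalaldehyde, which is reduced further, and neither stereocentre is touched.

Step 10
Reactants: 12 triol
Product: 13 (2S)-2-[(4S)-4-{[4-(benzyloxy)-3-methoxyphenyl]methyl}-2,2-dimethyl-1,3-dioxolan-4-yl]-3-[3-bromo-5-methoxy-4-(prop-2-enyloxy)phenyl]propan-1-ol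
Conditions: Me2C(OMe)2, PPTS (cat.), acetone, rt
Reagents that add atoms: 2,2-dimethoxypropane, COC(C)(C)OC
Why: Acetonide formation under thermodynamic control prefers the five-membered dioxolane of the 1,2-diol over a 1,3-dioxane; it masks the tertiary hydroxyl and its CH2OH, which could otherwise add to the quinone methide of step 12.

Step 11
Reactants: 13 acetonide allyl ether
Product: 14 2-bromo-4-{(2S)-2-[(4S)-4-{[4-(benzyloxy)-3-methoxyphenyl]methyl}-2,2-dimethyl-1,3-dioxolan-4-yl]-3-hydroxypropyl}-6-methoxyphenol
Conditions: Pd(PPh3)4 (3 mol %), K2CO3, MeOH, rt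
Reagents that add atoms: none
Why: Tsuji–Trost-type deallylation: zerovalent palladium ionizes the aryl allyl ether and methoxide takes the allyl group; benzyl ether, acetonide and the aryl bromide (slow oxidative addition at rt) should remain.

Step 12
Reactants: 14 ring C phenol
Product: 16 (1S,2S,3S)-7-(benzyloxy)-1-(3-bromo-4-hydroxy-5-methoxyphenyl)-2-(hydroxymethyl)-6-methoxytetralin, C3 spiro-fused to a 2,2-dimethyl-1,3-dioxolane (O and CH2 on C3), via p-quinone methide 15 (not isolated)
Conditions: DDQ (1.05 equiv), CH2Cl2, 0 °C; then TFA (3 equiv), −20 to 0 °C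
Reagents that add atoms: none
Why: DDQ dehydrogenates the only free 4-alkylphenol to quinone methide 15, and acid then triggers an intramolecular Friedel–Crafts alkylation by ring D para to its methoxy group (six-membered ring). C1 is set trans to the C2 arm because the aryl group takes a pseudo-equatorial position in the chair-like transition state.

Step 13
Reactants: 16 tetralin phenol
Product: 17 Tet-substituted 2-(benzyloxy)-1-bromo-3-methoxybenzene: 1-(benzyloxy)-2-bromo-6-methoxy-4-(Tet)benzene
Conditions: NaH, BnBr, Bu4NI (cat.), DMF, 0 °C to rt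
Reagents that add atoms: benzyl bromide, BrCc1ccccc1
Why: Williamson benzylation of the phenoxide and of the primary alkoxide in one operation; no other acidic site is present.

Step 14
Reactants: 1 5-bromovanillin
Product: 18 4-(benzyloxy)-3-bromo-5-methoxybenzaldehyde
Conditions: BnBr, K2CO3, DMF, rt
Reagents that add atoms: benzyl bromide, BrCc1ccccc1
Why: Williamson ether synthesis on the phenoxide.

Step 15
Reactants: 18 4-(benzyloxy)-3-bromo-5-methoxybenzaldehyde
Product: 19 4-(benzyloxy)-3-methoxy-5-(4,4,5,5-tetramethyl-1,3,2-dioxaborolan-2-yl)benzaldehyde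
Conditions: B2pin2, PdCl2(dppf) (3 mol %), KOAc, 1,4-dioxane, 85 °C
Reagents that add atoms: bis(pinacolato)diboron, CC1(C)OB(OC1(C)C)B1OC(C)(C)C(C)(C)O1
Why: Miyaura borylation of an aryl bromide; the weak base KOAc leaves the aldehyde alone and prevents homocoupling.

Step 16
Reactants: 17 tetralin aryl bromide; 19 formyl arylboronate
Product: 20 ArBC-carbaldehyde: 4-(benzyloxy)-3-methoxy-5-[2-(benzyloxy)-3-methoxy-5-(Tet)phenyl]benzaldehyde
Conditions: Pd(OAc)2 (3 mol %), SPhos (6 mol %), K3PO4, toluene/H2O, 80 °C
Reagents that add atoms: none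
Why: Suzuki–Miyaura coupling; the bulky electron-rich biarylphosphine is suited to two ortho-alkoxy partners, and aldehyde, acetonide and benzyl ethers are tolerated.

Step 17
Reactants: 20 ArBC-carbaldehyde
Product: 21 1-(ArBC)prop-2-en-1-ol, both C1 epimers
Conditions: CH2=CHMgBr, THF, −78 to 0 °C
Reagents that add atoms: vinylmagnesium bromide, C=C[Mg]Br
Why: Grignard addition to an aromatic aldehyde; the tetralin stereocentres are too remote to bias the new carbinol centre, so both epimers are expected in similar amounts.

Step 18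
Reactants: 21 1-(ArBC)prop-2-en-1-ol (epimers)
Product: 22 (R)-(ArBC)[(2S)-oxiran-2-yl]methanol
Conditions: Ti(OiPr)4 (1.0 equiv), D-(−)-DIPT (1.2 equiv), tBuOOH (0.6 equiv), 4 Å MS, CH2Cl2, −20 °C
Reagents that add atoms: tert-butyl hydroperoxide, CC(C)(C)OO
Why: Sharpless kinetic resolution applied to the epimer pair: with the D-(−)-tartrate complex the (1S)-epimer of 21 is the fast-reacting one and gives the erythro epoxy alcohol, while the (1R)-epimer is left, separated and can be recycled by oxidation and reduction. The carbinol centre selected here becomes oxolane C2.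

Step 19
Reactants: 23 5-bromo-2-methoxyphenol
Product: 24 2-(benzyloxy)-4-bromo-1-methoxybenzene
Conditions: BnBr, K2CO3, acetone, reflux
Reagents that add atoms: benzyl bromide, BrCc1ccccc1
Why: Williamson ether synthesis on the phenoxide.

Step 20
Reactants: 24 2-(benzyloxy)-4-bromo-1-methoxybenzene; 25 propargyl alcohol
Product: 26 3-[3-(benzyloxy)-4-methoxyphenyl]prop-2-yn-1-ol
Conditions: PdCl2(PPh3)2 (3 mol %), CuI (5 mol %), iPr2NH, DMF, 70 °C
Reagents that add atoms: none
Why: Sonogashira coupling of a terminal alkyne with an aryl bromide; heating compensates for the electron-rich bromide.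

Step 21
Reactants: 26 3-[3-(benzyloxy)-4-methoxyphenyl]prop-2-yn-1-ol
Product: 27 2-(benzyloxy)-4-(3-bromoprop-1-yn-1-yl)-1-methoxybenzene
Conditions: CBr4, PPh3, CH2Cl2, 0 °C
Reagents that add atoms: tetrabromomethane, BrC(Br)(Br)Br
Why: Appel bromination under neutral conditions, which suits the ionizable aryl propargyl system; the bromide is used at once.

Step 22
Reactants: 22 epoxy alcohol; 27 aryl propargyl bromide
Product: 28 2-(benzyloxy)-1-methoxy-4-{3-[(R)-(ArBC)((2S)-oxiran-2-yl)methoxy]prop-1-yn-1-yl}benzene
Conditions: NaH, THF/DMF, 0 °C; then 27, Bu4NI (cat.), 0 °C to rt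
Reagents that add atoms: none
Why: Williamson etherification of the secondary alkoxide with a reactive propargylic bromide; at 0 °C in an aprotic medium alkylation should outrun Payne rearrangement of the epoxy alkoxide.

Step 23
Reactants: 28 epoxy aryl-propargyl ether
Product: 30 [(2S,3R,4E)-2-(ArBC)-4-{[3-(benzyloxy)-4-methoxyphenyl]methylidene}oxolan-3-yl]methanol, via titanium alkoxide 29 (not isolated)
Conditions: Cp2TiCl2 (2.5 equiv), Zn dust, THF, rt, slow addition of 28 at high dilution; then aq. NaH2PO4
Reagents that add atoms: none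
Why: Cp2TiCl (trivalent titanium, made in the flask from Cp2TiCl2 and Zn) transfers one electron to the oxirane of 28, and the C–O bond to the internal carbon breaks homolytically to give the secondary C3 radical with a tetravalent titanium alkoxide on the terminal carbon. The closest known reaction type is the Nugent–RajanBabu reductive epoxide opening used for radical cyclization of epoxy propargyl ethers to 4-alkylidene oxolanes. The radical adds to the nearer alkyne carbon in a 5-exo-dig closure, which forms C3–C4 and closes the oxolane; 6-endo attack is disfavoured stereoelectronically and would not give the stabilized α-aryl vinyl radical. That vinyl radical takes a hydrogen atom from THF (or is reduced by a second Cp2TiCl and protonated on work-up), and hydrolysis of alkoxide 29 releases the CH2OH group. The new stereocentre C3 is controlled by C2: in the envelope-like transition state the ring B aryl is pseudo-equatorial and the CH2O–Ti arm takes the position trans to it, while the oxirane configuration is lost in the planar radical. The step needs opening towards the secondary radical (secured by radical stability), cyclization faster than capture of the radical by a second titanium centre and β-alkoxide loss (secured by the ether tether, slow addition and dilution), and inertness of benzyl ethers, acetonide and aryl ethers towards Cp2TiCl. Hydrogen delivery to the linear vinyl radical from the less hindered C5 side should give the E alkene.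

Step 24
Reactants: 30 benzylidene oxolane alcohol
Product: 31 tert-butyldimethylsilyl ether of 30: (2S,3R,4E)-2-(ArBC)-4-{[3-(benzyloxy)-4-methoxyphenyl]methylidene}-3-{[(tert-butyldimethylsilyl)oxy]methyl}oxolane
Conditions: TBSCl, imidazole, DMF, rt
Reagents that add atoms: tert-butyldimethylsilyl chloride, CC(C)(C)[Si](C)(C)Cl
Why: Silylation of the primary alcohol removes any hydroxyl-directing effect and makes the C3 arm a bulky shield for the next step.

Step 25
Reactants: 31 silyl ether
Product: 32 (2S,3R,4S)-2-(ArBC)-3-{[(tert-butyldimethylsilyl)oxy]methyl}oxolane-4-spiro-2'-oxirane carrying 3-(benzyloxy)-4-methoxyphenyl on oxirane C3' (S), oxirane oxygen anti to the C3 arm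
Conditions: dimethyldioxirane (1.2 equiv), acetone/CH2Cl2, −30 to 0 °C
Reagents that add atoms: dimethyldioxirane, CC1(C)OO1
Why: Epoxidation of the electron-rich trisubstituted alkene by a neutral dioxirane, which avoids acid opening of the p-alkoxyaryl epoxide. Allylic 1,3-strain with the benzylidene aryl pushes the C3 silyloxymethyl arm pseudo-axial, so oxygen is delivered to the opposite face and fixes the C4–O configuration.

Step 26
Reactants: 32 spiro epoxide
Product: 33 (2S,3R,4S)-2-(ArBC)-4-{[3-(benzyloxy)-4-methoxyphenyl]methyl}-3-{[(tert-butyldimethylsilyl)oxy]methyl}oxolan-4-ol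
Conditions: LiAlH4, THF, 0 °C to rt
Reagents that add atoms: none
Why: Reductive epoxide opening: hydride attacks the benzylic, less substituted oxirane carbon in an SN2 sense, so the C4–O bond and its configuration are kept and the benzylic carbon becomes CH2.

Step 27
Reactants: 33 silyl ether acetonide
Product: 34 pentabenzyl ether of the target: (2S,3R,4S)-4-{[3-(benzyloxy)-4-methoxyphenyl]methyl}-3-(hydroxymethyl)-2-(biaryl)oxolan-4-ol with free tetralin C3–OH and C3–CH2OH
Conditions: AcOH/THF/H2O (3:1:1), 45 °C
Reagents that add atoms: none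
Why: Mild acid hydrolysis of the primary silyl ether and of the isopropylidene acetal; with the ring B oxygen still benzylated the benzylic C2–O1 bond should not ionize under these conditions.

Step 28
Reactants: 34 pentabenzyl ether
Product: 35 CNP0252244.1
Conditions: H2 (1 atm), 10% Pd/C, EtOAc/MeOH, rt, stopped after uptake of five equivalents
Reagents that add atoms: none
Why: Hydrogenolysis of four aryl benzyl ethers and one alkyl benzyl ether; these cleave faster than the cyclic benzylic C2–O1 ether under neutral conditions, and no stereocentre is affected.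

## Compound list

1 | 5-bromovanillin | O=Cc1cc(Br)c(O)c(OC)c1 | starting material
2 | 3-bromo-5-methoxy-4-(prop-2-enyloxy)benzaldehyde | O=Cc1cc(Br)c(OCC=C)c(OC)c1 | intermediate
3 | [3-bromo-5-methoxy-4-(prop-2-enyloxy)phenyl]methanol | OCc1cc(Br)c(OCC=C)c(OC)c1 | intermediate
4 | 1-bromo-5-(bromomethyl)-3-methoxy-2-(prop-2-enyloxy)benzene | BrCc1cc(Br)c(OCC=C)c(OC)c1 | intermediate
5 | diisopropyl (S)-malate | CC(C)OC(=O)C[C@H](O)C(=O)OC(C)C | starting material
6 | diisopropyl (2S,3R)-3-{[3-bromo-5-methoxy-4-(prop-2-enyloxy)phenyl]methyl}-2-hydroxybutanedioate | CC(C)OC(=O)[C@@H](O)[C@@H](Cc1cc(Br)c(OCC=C)c(OC)c1)C(=O)OC(C)C | intermediate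
7 | (2S,3R)-3-{[3-bromo-5-methoxy-4-(prop-2-enyloxy)phenyl]methyl}-2-hydroxybutanedioic acid | OC(=O)[C@@H](O)[C@@H](Cc1cc(Br)c(OCC=C)c(OC)c1)C(=O)O | intermediate
8 | (2R)-3-[3-bromo-5-methoxy-4-(prop-2-enyloxy)phenyl]-2-[(2S,4S)-2-tert-butyl-5-oxo-1,3-dioxolan-4-yl]propanoic acid | O=C1O[C@@H](C(C)(C)C)O[C@H]1[C@@H](Cc1cc(Br)c(OCC=C)c(OC)c1)C(=O)O | intermediate
9 | [4-(benzyloxy)-3-methoxyphenyl]methanol | OCc1ccc(OCc2ccccc2)c(OC)c1 | starting material
10 | 1-(benzyloxy)-4-(bromomethyl)-2-methoxybenzene | BrCc1ccc(OCc2ccccc2)c(OC)c1 | intermediate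
11 | (2R)-2-[(2S,4S)-4-{[4-(benzyloxy)-3-methoxyphenyl]methyl}-2-tert-butyl-5-oxo-1,3-dioxolan-4-yl]-3-[3-bromo-5-methoxy-4-(prop-2-enyloxy)phenyl]propanoic acid | O=C1O[C@@H](C(C)(C)C)O[C@@]1(Cc1ccc(OCc2ccccc2)c(OC)c1)[C@@H](Cc1cc(Br)c(OCC=C)c(OC)c1)C(=O)O | intermediate
12 | (2S,3S)-2-{[4-(benzyloxy)-3-methoxyphenyl]methyl}-3-{[3-bromo-5-methoxy-4-(prop-2-enyloxy)phenyl]methyl}butane-1,2,4-triol | COc1cc(C[C@@](O)(CO)[C@@H](Cc2cc(Br)c(OCC=C)c(OC)c2)CO)ccc1OCc1ccccc1 | intermediate
13 | (2S)-2-[(4S)-4-{[4-(benzyloxy)-3-methoxyphenyl]methyl}-2,2-dimethyl-1,3-dioxolan-4-yl]-3-[3-bromo-5-methoxy-4-(prop-2-enyloxy)phenyl]propan-1-ol | COc1cc(C[C@@]2(COC(C)(C)O2)[C@@H](Cc2cc(Br)c(OCC=C)c(OC)c2)CO)ccc1OCc1ccccc1 | intermediate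
14 | 2-bromo-4-{(2S)-2-[(4S)-4-{[4-(benzyloxy)-3-methoxyphenyl]methyl}-2,2-dimethyl-1,3-dioxolan-4-yl]-3-hydroxypropyl}-6-methoxyphenol | COc1cc(C[C@@]2(COC(C)(C)O2)[C@@H](Cc2cc(Br)c(O)c(OC)c2)CO)ccc1OCc1ccccc1 | intermediate
15 | p-quinone methide of 14 (2-bromo-6-methoxy-4-alkylidenecyclohexa-2,5-dienone) | COc1cc(C[C@@]2(COC(C)(C)O2)[C@@H](C=C2C=C(Br)C(=O)C(OC)=C2)CO)ccc1OCc1ccccc1 | intermediate (not isolated)
16 | (1S,2S,3S)-7-(benzyloxy)-1-(3-bromo-4-hydroxy-5-methoxyphenyl)-2-(hydroxymethyl)-6-methoxytetralin-3-spiro-4'-(2',2'-dimethyl-1',3'-dioxolane) | COc1cc(cc(Br)c1O)[C@H]1c2cc(OCc3ccccc3)c(OC)cc2C[C@@]2(COC(C)(C)O2)[C@@H]1CO | intermediate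
17 | 1-(benzyloxy)-2-bromo-6-methoxy-4-(Tet)benzene | COc1cc(cc(Br)c1OCc1ccccc1)[C@H]1c2cc(OCc3ccccc3)c(OC)cc2C[C@@]2(COC(C)(C)O2)[C@@H]1COCc1ccccc1 | intermediate
18 | 4-(benzyloxy)-3-bromo-5-methoxybenzaldehyde | O=Cc1cc(Br)c(OCc2ccccc2)c(OC)c1 | intermediate
19 | 4-(benzyloxy)-3-methoxy-5-(4,4,5,5-tetramethyl-1,3,2-dioxaborolan-2-yl)benzaldehyde | O=Cc1cc(B2OC(C)(C)C(C)(C)O2)c(OCc2ccccc2)c(OC)c1 | intermediate
20 | 4-(benzyloxy)-3-methoxy-5-[2-(benzyloxy)-3-methoxy-5-(Tet)phenyl]benzaldehyde | O=Cc1cc(OC)c(OCc2ccccc2)c(c1)-c1cc(cc(OC)c1OCc1ccccc1)[C@H]1c2cc(OCc3ccccc3)c(OC)cc2C[C@@]2(COC(C)(C)O2)[C@@H]1COCc1ccccc1 | intermediate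
21 | 1-(ArBC)prop-2-en-1-ol, both C1 epimers | C=CC(O)c1cc(OC)c(OCc2ccccc2)c(c1)-c1cc(cc(OC)c1OCc1ccccc1)[C@H]1c2cc(OCc3ccccc3)c(OC)cc2C[C@@]2(COC(C)(C)O2)[C@@H]1COCc1ccccc1 | intermediate
22 | (R)-(ArBC)[(2S)-oxiran-2-yl]methanol | O[C@H](c1cc(OC)c(OCc2ccccc2)c(c1)-c1cc(cc(OC)c1OCc1ccccc1)[C@H]1c2cc(OCc3ccccc3)c(OC)cc2C[C@@]2(COC(C)(C)O2)[C@@H]1COCc1ccccc1)[C@@H]1CO1 | intermediate
23 | 5-bromo-2-methoxyphenol | COc1ccc(Br)cc1O | starting material
24 | 2-(benzyloxy)-4-bromo-1-methoxybenzene | COc1ccc(Br)cc1OCc1ccccc1 | intermediate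
25 | propargyl alcohol | C#CCO | starting material
26 | 3-[3-(benzyloxy)-4-methoxyphenyl]prop-2-yn-1-ol | COc1ccc(C#CCO)cc1OCc1ccccc1 | intermediate
27 | 2-(benzyloxy)-4-(3-bromoprop-1-yn-1-yl)-1-methoxybenzene | COc1ccc(C#CCBr)cc1OCc1ccccc1 | intermediate
28 | 2-(benzyloxy)-1-methoxy-4-{3-[(R)-(ArBC)((2S)-oxiran-2-yl)methoxy]prop-1-yn-1-yl}benzene | COc1ccc(C#CCO[C@H](c2cc(OC)c(OCc3ccccc3)c(c2)-c2cc(cc(OC)c2OCc2ccccc2)[C@H]2c3cc(OCc4ccccc4)c(OC)cc3C[C@@]3(COC(C)(C)O3)[C@@H]2COCc2ccccc2)[C@@H]2CO2)cc1OCc1ccccc1 | intermediate
29 | chlorobis(cyclopentadienyl)titanium alkoxide of 30 (Ti on the CH2O oxygen) | COc1ccc(/C=C2/CO[C@H](c3cc(OC)c(OCc4ccccc4)c(c3)-c3cc(cc(OC)c3OCc3ccccc3)[C@H]3c4cc(OCc5ccccc5)c(OC)cc4C[C@@]4(COC(C)(C)O4)[C@@H]3COCc3ccccc3)[C@H]2CO[Ti](Cl)(C3C=CC=C3)C3C=CC=C3)cc1OCc1ccccc1 | intermediate (not isolated)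
30 | [(2S,3R,4E)-2-(ArBC)-4-{[3-(benzyloxy)-4-methoxyphenyl]methylidene}oxolan-3-yl]methanol | COc1ccc(/C=C2/CO[C@H](c3cc(OC)c(OCc4ccccc4)c(c3)-c3cc(cc(OC)c3OCc3ccccc3)[C@H]3c4cc(OCc5ccccc5)c(OC)cc4C[C@@]4(COC(C)(C)O4)[C@@H]3COCc3ccccc3)[C@H]2CO)cc1OCc1ccccc1 | intermediate
31 | (2S,3R,4E)-2-(ArBC)-4-{[3-(benzyloxy)-4-methoxyphenyl]methylidene}-3-{[(tert-butyldimethylsilyl)oxy]methyl}oxolane | COc1ccc(/C=C2/CO[C@H](c3cc(OC)c(OCc4ccccc4)c(c3)-c3cc(cc(OC)c3OCc3ccccc3)[C@H]3c4cc(OCc5ccccc5)c(OC)cc4C[C@@]4(COC(C)(C)O4)[C@@H]3COCc3ccccc3)[C@H]2CO[Si](C)(C)C(C)(C)C)cc1OCc1ccccc1 | intermediate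
32 | (2S,3R,4S)-2-(ArBC)-3-{[(tert-butyldimethylsilyl)oxy]methyl}oxolane-4-spiro-2'-oxirane with (3'S)-3'-[3-(benzyloxy)-4-methoxyphenyl], oxirane O anti to the C3 arm | COc1ccc([C@@H]2O[C@@]23CO[C@H](c4cc(OC)c(OCc5ccccc5)c(c4)-c4cc(cc(OC)c4OCc4ccccc4)[C@H]4c5cc(OCc6ccccc6)c(OC)cc5C[C@@]5(COC(C)(C)O5)[C@@H]4COCc4ccccc4)[C@H]3CO[Si](C)(C)C(C)(C)C)cc1OCc1ccccc1 | intermediate
33 | (2S,3R,4S)-2-(ArBC)-4-{[3-(benzyloxy)-4-methoxyphenyl]methyl}-3-{[(tert-butyldimethylsilyl)oxy]methyl}oxolan-4-ol | COc1ccc(C[C@@]2(O)CO[C@H](c3cc(OC)c(OCc4ccccc4)c(c3)-c3cc(cc(OC)c3OCc3ccccc3)[C@H]3c4cc(OCc5ccccc5)c(OC)cc4C[C@@]4(COC(C)(C)O4)[C@@H]3COCc3ccccc3)[C@H]2CO[Si](C)(C)C(C)(C)C)cc1OCc1ccccc1 | intermediate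
34 | pentabenzyl ether of the target (benzyl on the four phenols and on the tetralin C2 CH2OH; all other hydroxyls free) | COc1ccc(C[C@@]2(O)CO[C@H](c3cc(OC)c(OCc4ccccc4)c(c3)-c3cc(cc(OC)c3OCc3ccccc3)[C@H]3c4cc(OCc5ccccc5)c(OC)cc4C[C@@](O)(CO)[C@@H]3COCc3ccccc3)[C@H]2CO)cc1OCc1ccccc1 | intermediate
35 | CNP0252244.1: (2S,3R,4S)-2-{4-hydroxy-3-[2-hydroxy-3-methoxy-5-((1S,2S,3S)-3,7-dihydroxy-2,3-bis(hydroxymethyl)-6-methoxytetralin-1-yl)phenyl]-5-methoxyphenyl}-4-[(3-hydroxy-4-methoxyphenyl)methyl]-3-(hydroxymethyl)oxolan-4-ol | COc1ccc(C[C@@]2(O)CO[C@H](c3cc(OC)c(O)c(-c4cc([C@H]5c6cc(O)c(OC)cc6C[C@@](O)(CO)[C@@H]5CO)cc(OC)c4O)c3)[C@H]2CO)cc1O | target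

## Step count and least certain steps

Total step count: 28. Longest linear sequence: 22 steps (1–6, 8–13, 16–18, 22–28, counted from 1).

**Step 23 (key step).** The C3 radical may be captured by a second trivalent titanium centre before it cyclizes, after which β-alkoxide loss would expel the propargyl ether; this is the usual competing path of titanocene epoxide openings. The 2,3-trans preference may also be incomplete, because only one pseudo-equatorial aryl group controls it. The fallback sets out from 28 and returns at 30, replacing the titanium-mediated reductive opening by a tin hydride chain. The oxirane of 28 is opened with aqueous KOH in DMSO to the 1,2-diol F1. This is closed with thiocarbonyldiimidazole to the cyclic thionocarbonate F2. Bu3SnH with AIBN in hot toluene then fragments the thionocarbonate towards the more stable secondary C3 radical (Barton–McCombie-type cleavage of a cyclic thionocarbonate), which closes 5-exo-dig onto the aryl alkyne. Basic methanolysis of the tin thiocarbonate left on the primary oxygen gives 30.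

**Step 12 (quinone methide closure).** The quinone methide may tautomerize to the 4-alkenylphenol before the arene attacks, which would erase the adjacent stereocentre, or the cation may be intercepted by an acetal oxygen with loss of the acetonide. The fallback sets out from 14 and returns at 16, separating oxidation from ionization. DDQ oxidation of 14 in CH2Cl2/MeOH traps the quinone methide at once as the benzylic methyl ether F3 (both epimers at the new ether carbon). After purification, Sc(OTf)3 (10 mol %) in CH2Cl2 at 0 °C ionizes the ether for the same Friedel–Crafts closure under much less acidic conditions.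

**Step 18 (selection of the carbinol epimer).** The rate difference between the two epimers of 21 may be too small for clean separation on so large a substrate, or the electron-rich benzylic epoxy alcohol may be opened by the titanium Lewis acid; at best half of 21 is used. The fallback sets out from 20 and returns at 22, setting the carbinol centre by reagent-controlled addition instead of resolution. Me2Zn, trimethylsilylacetylene and the appropriate enantiomer of a ProPhenol ligand should add to 20 to give the silylated propargylic alcohol F4. K2CO3 in MeOH gives the terminal alkynol F5. Semi-hydrogenation over Pd/CaCO3 poisoned with Pb(OAc)2 and quinoline gives the single (1S)-allylic alcohol F6. The same titanium/D-(−)-tartrate epoxidation, now a matched substrate–reagent pair and no longer a resolution, gives 22.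

**Step 25 (face-selective epoxidation).** Facial discrimination may be insufficient if the C2 aryl on the other face competes with the C3 arm, and the p-alkoxyaryl epoxide may rearrange or open before it is reduced. The fallback sets out from 31 and returns at 33, replacing epoxide chemistry by dihydroxylation and radical deoxygenation. OsO4 (cat.) with N-methylmorpholine N-oxide, a bulkier oxidant that should respond more strongly to the shielding arm, gives the diol F7 with the tertiary hydroxyl anti to the C3 arm. Thiocarbonyldiimidazole gives the cyclic thionocarbonate F8. Bu3SnH with AIBN cleaves the benzylic C–O bond (the benzylic radical is the more stable fragment), and basic methanolysis of the remaining tin thiocarbonate on the tertiary oxygen gives 33.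

Further compounds
F1 | step 23 | (2S,3R)-3-(ArBC)-3-{3-[3-(benzyloxy)-4-methoxyphenyl]prop-2-ynyloxy}propane-1,2-diol (diol from hydrolysis of the oxirane of 28, secondary carbinol configured as the oxirane carbon) | COc1ccc(C#CCO[C@H](c2cc(OC)c(OCc3ccccc3)c(c2)-c2cc(cc(OC)c2OCc2ccccc2)[C@H]2c3cc(OCc4ccccc4)c(OC)cc3C[C@@]3(COC(C)(C)O3)[C@@H]2COCc2ccccc2)[C@@H](O)CO)cc1OCc1ccccc1
F2 | step 23 | cyclic thionocarbonate (1,3-dioxolane-2-thione) of F1 | COc1ccc(C#CCO[C@H](c2cc(OC)c(OCc3ccccc3)c(c2)-c2cc(cc(OC)c2OCc2ccccc2)[C@H]2c3cc(OCc4ccccc4)c(OC)cc3C[C@@]3(COC(C)(C)O3)[C@@H]2COCc2ccccc2)[C@@H]2COC(=S)O2)cc1OCc1ccccc1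
F3 | step 12 | benzylic methyl ether of 14 (methoxy on the ring C benzylic carbon, both epimers) | COc1cc(C[C@@]2(COC(C)(C)O2)[C@@H](C(OC)c2cc(Br)c(O)c(OC)c2)CO)ccc1OCc1ccccc1
F4 | step 18 | (1R)-1-(ArBC)-3-(trimethylsilyl)prop-2-yn-1-ol | C[Si](C)(C)C#C[C@H](O)c1cc(OC)c(OCc2ccccc2)c(c1)-c1cc(cc(OC)c1OCc1ccccc1)[C@H]1c2cc(OCc3ccccc3)c(OC)cc2C[C@@]2(COC(C)(C)O2)[C@@H]1COCc1ccccc1
F5 | step 18 | (1S)-1-(ArBC)prop-2-yn-1-ol | C#C[C@H](O)c1cc(OC)c(OCc2ccccc2)c(c1)-c1cc(cc(OC)c1OCc1ccccc1)[C@H]1c2cc(OCc3ccccc3)c(OC)cc2C[C@@]2(COC(C)(C)O2)[C@@H]1COCc1ccccc1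
F6 | step 18 | (1S)-1-(ArBC)prop-2-en-1-ol | C=C[C@H](O)c1cc(OC)c(OCc2ccccc2)c(c1)-c1cc(cc(OC)c1OCc1ccccc1)[C@H]1c2cc(OCc3ccccc3)c(OC)cc2C[C@@]2(COC(C)(C)O2)[C@@H]1COCc1ccccc1
F7 | step 25 | (2S,3R,4S)-2-(ArBC)-4-{(S)-[3-(benzyloxy)-4-methoxyphenyl](hydroxy)methyl}-3-{[(tert-butyldimethylsilyl)oxy]methyl}oxolan-4-ol | COc1ccc([C@H](O)[C@@]2(O)CO[C@H](c3cc(OC)c(OCc4ccccc4)c(c3)-c3cc(cc(OC)c3OCc3ccccc3)[C@H]3c4cc(OCc5ccccc5)c(OC)cc4C[C@@]4(COC(C)(C)O4)[C@@H]3COCc3ccccc3)[C@H]2CO[Si](C)(C)C(C)(C)C)cc1OCc1ccccc1
F8 | step 25 | cyclic thionocarbonate of F7 (spiro 1,3-dioxolane-2-thione on oxolane C4 and the benzylic carbon) | COc1ccc([C@@H]2OC(=S)O[C@@]23CO[C@H](c4cc(OC)c(OCc5ccccc5)c(c4)-c4cc(cc(OC)c4OCc4ccccc4)[C@H]4c5cc(OCc6ccccc6)c(OC)cc5C[C@@]5(COC(C)(C)O5)[C@@H]4COCc4ccccc4)[C@H]3CO[Si](C)(C)C(C)(C)C)cc1OCc1ccccc1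
A1 | alternative 1 | target as its ring A p-toluenesulfonate | COc1ccc(C[C@@]2(O)CO[C@H](c3cc(OC)c(O)c(-c4cc([C@H]5c6cc(O)c(OC)cc6C[C@@](O)(CO)[C@@H]5CO)cc(OC)c4O)c3)[C@H]2CO)cc1OS(=O)(=O)c1ccc(C)cc1
A2 | alternative 1 | unsymmetrical bis-oxolane: biaryl carrying the ring A tosylate oxolane on ring B and a 4-(4-hydroxy-3-methoxybenzyl)-4-hydroxy-3-(hydroxymethyl)oxolan-2-yl group on ring C | COc1ccc(C[C@@]2(O)CO[C@H](c3cc(OC)c(O)c(c3)-c3cc(cc(OC)c3O)[C@H]3OC[C@](O)(Cc4ccc(O)c(OC)c4)[C@@H]3CO)[C@H]2CO)cc1OS(=O)(=O)c1ccc(C)cc1
A3 | alternative 2 | 3-hydroxy-4-oxo tetralin on the protected biaryl (ring B as dioxolane acetal and silyl ether) | C1COC(O1)c1cc(OC)c(O[Si](C)(C)C(C)(C)C)c(c1)-c1cc(cc(OC)c1OCc1ccccc1)[C@H]1c2cc(OCc3ccccc3)c(OC)cc2C(=O)[C@@](O)(COCc2ccccc2)[C@@H]1COCc1ccccc1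
A4 | alternative 2 | keto aldehyde: 1,1-diarylmethine bearing the ring D aldehyde and a 1-(benzyloxy)-3-[(benzyloxy)methyl]butan-2-one chain | C1COC(O1)c1cc(OC)c(O[Si](C)(C)C(C)(C)C)c(c1)-c1cc(cc(OC)c1OCc1ccccc1)[C@@H](c1cc(OCc2ccccc2)c(OC)cc1C=O)[C@@H](COCc1ccccc1)C(=O)COCc1ccccc1
A5 | alternative 3 | protected target with free ring B phenol (benzyl ethers and acetonide) | COc1ccc(C[C@@]2(O)CO[C@H](c3cc(OC)c(O)c(c3)-c3cc(cc(OC)c3OCc3ccccc3)[C@H]3c4cc(OCc5ccccc5)c(OC)cc4C[C@@]4(COC(C)(C)O4)[C@@H]3COCc3ccccc3)[C@H]2CO)cc1OCc1ccccc1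
A6 | alternative 3 | open-chain triol: ring B 4-hydroxybenzyl on the CH carbon and ring A benzyl on the carbinol carbon of a 2-substituted butane-1,2,4-triol | COc1ccc(C[C@@](O)(CO)[C@H](CO)Cc2cc(OC)c(O)c(c2)-c2cc(cc(OC)c2OCc2ccccc2)[C@H]2c3cc(OCc4ccccc4)c(OC)cc3C[C@@]3(COC(C)(C)O3)[C@@H]2COCc2ccccc2)cc1OCc1ccccc1
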